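## Retrosynthetic overview

1. Target 24 ⇒ aryl bromide 21 + zinc homoenolate of methyl 3-bromopropanoate (Negishi). The side-chain ester enters last, after the C3 ester has been reduced.
2. 21 ⇒ hydride reduction of trans ester 20 ⇒ oxidative ring contraction of (S)-flavanone 17 (trivalent iodine, 1,2-shift of the ring A carbon from C4 to C3). The six-membered ring C is made first and then contracted to the dihydrofuran.
3. (S)-17 ⇒ asymmetric CuH conjugate reduction of flavone 15 ⇒ condensation, cyclisation and dehydrogenation of acetophenone 6 with aldehyde 12.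
4. 6 ⇐ catechol (methylation, para-bromination, Fries acetylation with Ac2O); 12 ⇐ p-cresol (bromination/hydrolysis, Cu-catalysed methoxylation, pivaloylation).

Assumption: the DTBM-SEGPHOS antipode written in step 7 is taken to be the one that gives the (2S) product; if the sense of induction is the opposite, the other antipode is used.

## Route

Step 1
Reactants: 1 catechol (benzene-1,2-diol)
Product: 2 guaiacol (2-methoxyphenol)
Conditions: MeI (1.0 equiv), K2CO3 (1.0 equiv), acetone, reflux
Reagents that add atoms: iodomethane, CI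
Why: Williamson O-methylation with one equivalent of MeI gives mainly the monoether, which is separated from catechol and veratrole by distillation.

Step 2
Reactants: 2 guaiacol
Product: 3 4-bromo-2-methoxyphenol
Conditions: NBS (1.0 equiv), MeCN, 0 °C
Reagents that add atoms: N-bromosuccinimide, O=C1CCC(=O)N1Br
Why: Electrophilic aromatic bromination goes para to the free hydroxyl, the stronger director.

Step 3
Reactants: 3 4-bromo-2-methoxyphenol; 4 acetic anhydride
Product: 6 1-(5-bromo-2-hydroxy-3-methoxyphenyl)ethan-1-one, via aryl acetate 5 (not isolated)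
Conditions: Ac2O (1.1 equiv), TfOH, 0 → 60 °C; ice-water
Reagents that add atoms: none
Why: One-pot O-acetylation and acid-mediated Fries rearrangement; the para position is blocked by bromine, so the acetyl group ends ortho to the hydroxyl as the hydrogen-bonded ketone.

Step 4
Reactants: 7 p-cresol (4-methylphenol)
Product: 10 3,5-dibromo-4-hydroxybenzaldehyde, via ring-dibrominated cresol 8 (not isolated), via benzal bromide 9 (not isolated)
Conditions: Br2 (2.05 equiv), 1,2-dichlorobenzene, 35 °C; Br2 (2.05 equiv), 155 °C; then H2O, 110 °C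
Reagents that add atoms: bromine, BrBr; water, O
Why: Ionic ring bromination ortho to the hydroxyl, radical side-chain bromination at high temperature and hydrolysis of the benzal bromide give the aldehyde (established bulk sequence).

Step 5
Reactants: 10 3,5-dibromo-4-hydroxybenzaldehyde
Product: 12 4-formyl-2,6-dimethoxyphenyl pivalate, via syringaldehyde sodium salt 11 (not isolated)
Conditions: NaOMe (3.5 equiv), CuCl (10 mol %), DMF, 115 °C (MeOH distilled off); then PivCl (2 equiv), 0 °C → rt
Reagents that add atoms: sodium methoxide, C[O-].[Na+]; pivaloyl chloride, CC(C)(C)C(Cl)=O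
Why: Copper-catalysed Ullmann-type methoxylation of both aryl bromides, then O-acylation of the phenoxide; the hindered, electron-poor pivalate shields the phenol from trivalent iodine and lowers the migratory aptitude of ring B.

Step 6
Reactants: 6 1-(5-bromo-2-hydroxy-3-methoxyphenyl)ethan-1-one; 12 4-formyl-2,6-dimethoxyphenyl pivalate
Product: 15 4-(6-bromo-8-methoxy-4-oxo-4H-chromen-2-yl)-2,6-dimethoxyphenyl pivalate (flavone), via chalcone 13 (not isolated), via racemic flavanone 14 (not isolated)
Conditions: pyrrolidine (0.5 equiv), EtOH, 70 °C; then I2 (10 mol %), DMSO, 130 °C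
Reagents that add atoms: none
Why: Amine-catalysed Claisen–Schmidt condensation and oxa-Michael closure of ring C, then iodine-catalysed dehydrogenation with DMSO as terminal oxidant, give the achiral flavone and erase the racemic C2 centre.

Step 7
Reactants: 15 flavone
Product: 17 4-[(2S)-6-bromo-8-methoxy-4-oxochroman-2-yl]-2,6-dimethoxyphenyl pivalate ((S)-flavanone), via silyl enol ether 16 (not isolated)
Conditions: Cu(OAc)2 (5 mol %), (S)-DTBM-SEGPHOS (5.5 mol %), (EtO)2MeSiH (2 equiv), PhMe, 25–40 °C; then 1 M HCl, THF, 0 °C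
Reagents that add atoms: none
Why: Proposed new method: copper hydride-catalysed asymmetric conjugate reduction of a flavone, not yet shown for 2-aryl-4H-chromen-4-ones – the bisphosphine-ligated CuH formed from Cu(OAc)2 and the silane delivers hydride to C2 of the vinylogous ester in the enantio-determining step (the chiral pocket tells the C2 aryl group from ring oxygen O1 and so sets the (2S) centre), the O-bound copper enolate is turned over by σ-bond metathesis with Si–H to silyl enol ether 16, which resists 1,2-reduction and in the base-free medium cannot racemise by retro-oxa-Michael opening before mild acid releases the ketone; closest known reaction type: CuH-catalysed asymmetric 1,4-reduction of β,β-disubstituted cyclic enones and 2-alkylchromones.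

Step 8
Reactants: 17 (S)-flavanone
Product: 20 methyl (2S,3S)-5-bromo-2-[3,5-dimethoxy-4-(pivaloyloxy)phenyl]-7-methoxy-2,3-dihydro-1-benzofuran-3-carboxylate (2,3-trans), via methyl enol ether 18 (not isolated), via orthoester 19 (not isolated)
Conditions: PhI(OAc)2 (1.2 equiv), HC(OMe)3, H2SO4 (cat.), rt; aq. NaHCO3
Reagents that add atoms: trimethyl orthoformate, COC(OC)OC; water, O
Why: Hypervalent-iodine oxidative ring contraction of a flavanone (1,2-aryl shift): trivalent iodine attacks C3 of the enol ether anti to the 2-aryl group, and the ring A carbon antiperiplanar to the C–I bond migrates from C4 to C3 with inversion as PhI leaves, which gives the trans ester with C2 untouched.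

Step 9
Reactants: 20 trans ester
Product: 21 4-[(2S,3R)-5-bromo-3-(hydroxymethyl)-7-methoxy-2,3-dihydro-1-benzofuran-2-yl]-2,6-dimethoxyphenol
Conditions: LiAlH4 (2.5 equiv), THF, −10 → 0 °C; H2O, aq. NaOH
Reagents that add atoms: none
Why: Hydride reduction turns the C3 ester into the primary alcohol and cleaves the pivalate in the same operation, with hydride addition outpacing enolisation so that C3 is not epimerised; the aryl bromide survives at this temperature.

Step 10
Reactants: 21 bromo diol; 22 methyl 3-bromopropanoate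
Product: 24 methyl 3-[(2S,3R)-2-(4-hydroxy-3,5-dimethoxyphenyl)-3-(hydroxymethyl)-7-methoxy-2,3-dihydro-1-benzofuran-5-yl]propanoate, via alkylzinc bromide 23 (not isolated)
Conditions: 22, Zn dust, LiCl, THF, 40 °C (3.5 equiv of 23); then 21, Pd(OAc)2 (4 mol %), SPhos (8 mol %), THF, 40 °C; aq. NH4Cl
Reagents that add atoms: none
Why: Negishi sp3–sp2 cross-coupling of the zinc homoenolate; Pd/SPhos tolerates the free phenol and alcohol (they consume two sacrificial equivalents of 23), and no stereocentre is touched.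

## Compound list

1 | catechol (benzene-1,2-diol) | Oc1ccccc1O | starting material
2 | guaiacol (2-methoxyphenol) | COc1ccccc1O | intermediate
3 | 4-bromo-2-methoxyphenol | COc1cc(Br)ccc1O | intermediate
4 | acetic anhydride | CC(=O)OC(C)=O | starting material
5 | 4-bromo-2-methoxyphenyl acetate | COc1cc(Br)ccc1OC(C)=O | intermediate
6 | 1-(5-bromo-2-hydroxy-3-methoxyphenyl)ethan-1-one | CC(=O)c1cc(Br)cc(OC)c1O | intermediate
7 | p-cresol (4-methylphenol) | Cc1ccc(O)cc1 | starting material
8 | 2,6-dibromo-4-methylphenol | Cc1cc(Br)c(O)c(Br)c1 | intermediate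
9 | 2,6-dibromo-4-(dibromomethyl)phenol | BrC(Br)c1cc(Br)c(O)c(Br)c1 | intermediate
10 | 3,5-dibromo-4-hydroxybenzaldehyde | O=Cc1cc(Br)c(O)c(Br)c1 | intermediate
11 | sodium 4-formyl-2,6-dimethoxyphenoxide (syringaldehyde sodium salt) | COc1cc(C=O)cc(OC)c1[O-].[Na+] | intermediate
12 | 4-formyl-2,6-dimethoxyphenyl pivalate | COc1cc(C=O)cc(OC)c1OC(=O)C(C)(C)C | intermediate
13 | 4-[(1E)-3-(5-bromo-2-hydroxy-3-methoxyphenyl)-3-oxoprop-1-en-1-yl]-2,6-dimethoxyphenyl pivalate (chalcone) | COc1cc(/C=C/C(=O)c2cc(Br)cc(OC)c2O)cc(OC)c1OC(=O)C(C)(C)C | intermediate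
14 | rac-4-(6-bromo-8-methoxy-4-oxochroman-2-yl)-2,6-dimethoxyphenyl pivalate (racemic flavanone) | Brc1cc(OC)c2c(c1)C(=O)CC(c1cc(OC)c(OC(=O)C(C)(C)C)c(OC)c1)O2 | intermediate
15 | 4-(6-bromo-8-methoxy-4-oxo-4H-chromen-2-yl)-2,6-dimethoxyphenyl pivalate (flavone) | Brc1cc(OC)c2c(c1)C(=O)C=C(c1cc(OC)c(OC(=O)C(C)(C)C)c(OC)c1)O2 | intermediate
16 | 4-[(2S)-6-bromo-4-{[diethoxy(methyl)silyl]oxy}-8-methoxy-2H-chromen-2-yl]-2,6-dimethoxyphenyl pivalate | Brc1cc(OC)c2c(c1)C(O[Si](C)(OCC)OCC)=C[C@@H](c1cc(OC)c(OC(=O)C(C)(C)C)c(OC)c1)O2 | intermediate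
17 | 4-[(2S)-6-bromo-8-methoxy-4-oxochroman-2-yl]-2,6-dimethoxyphenyl pivalate ((S)-flavanone) | Brc1cc(OC)c2c(c1)C(=O)C[C@@H](c1cc(OC)c(OC(=O)C(C)(C)C)c(OC)c1)O2 | intermediate
18 | 4-[(2S)-6-bromo-4,8-dimethoxy-2H-chromen-2-yl]-2,6-dimethoxyphenyl pivalate (methyl enol ether) | Brc1cc(OC)c2c(c1)C(OC)=C[C@@H](c1cc(OC)c(OC(=O)C(C)(C)C)c(OC)c1)O2 | intermediate
19 | 4-[(2S,3S)-5-bromo-7-methoxy-3-(trimethoxymethyl)-2,3-dihydro-1-benzofuran-2-yl]-2,6-dimethoxyphenyl pivalate (orthoester, 2,3-trans) | Brc1cc(OC)c2c(c1)[C@H](C(OC)(OC)OC)[C@@H](c1cc(OC)c(OC(=O)C(C)(C)C)c(OC)c1)O2 | intermediate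
20 | methyl (2S,3S)-5-bromo-2-[3,5-dimethoxy-4-(pivaloyloxy)phenyl]-7-methoxy-2,3-dihydro-1-benzofuran-3-carboxylate (2,3-trans) | Brc1cc(OC)c2c(c1)[C@H](C(=O)OC)[C@@H](c1cc(OC)c(OC(=O)C(C)(C)C)c(OC)c1)O2 | intermediate
21 | 4-[(2S,3R)-5-bromo-3-(hydroxymethyl)-7-methoxy-2,3-dihydro-1-benzofuran-2-yl]-2,6-dimethoxyphenol (2,3-trans) | Brc1cc(OC)c2c(c1)[C@H](CO)[C@@H](c1cc(OC)c(O)c(OC)c1)O2 | intermediate
22 | methyl 3-bromopropanoate | COC(=O)CCBr | starting material
23 | (3-methoxy-3-oxopropyl)zinc bromide | COC(=O)CC[Zn]Br | intermediate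
24 | methyl 3-[(2S,3R)-2-(4-hydroxy-3,5-dimethoxyphenyl)-3-(hydroxymethyl)-7-methoxy-2,3-dihydro-1-benzofuran-5-yl]propanoate (2,3-trans; CNP0362206.1) | COC(=O)CCc1cc(OC)c2c(c1)[C@H](CO)[C@@H](c1cc(OC)c(O)c(OC)c1)O2 | target

## Step count and risks

Total steps: 10. Longest linear sequence: 8 steps (1, 2, 3, 6, 7, 8, 9, 10 from catechol); the p-cresol branch joins at step 6.

Step 7 is the proposed new reaction. The 2-aryl vinylogous ester may react slowly or give modest ee. The fallback uses known chemistry and sets out from racemic flavanone 14, obtained by stopping step 6 before the I2/DMSO stage and completing the cyclisation by longer heating with pyrrolidine. Asymmetric transfer hydrogenation under dynamic kinetic resolution (RuCl(p-cymene)[(S,S)-TsDPEN], HCO2H/DBU, MeCN, 40 °C) reduces one enantiomer while the base racemises C2 through reversible retro-oxa-Michael opening. This gives the cis alcohol 4-[(2S,4S)-6-bromo-4-hydroxy-8-methoxychroman-2-yl]-2,6-dimethoxyphenyl pivalate F1. Oxidation with Dess–Martin periodinane (CH2Cl2, rt, no base) comes back to the route at 17.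

Step 8 may suffer from dehydrogenation back to flavone 15 (which can be returned to step 7), a competing 2,3-shift of ring B, or slow migration of the brominated ring A. The fallback is a Wolff ring contraction, again a 1,2-shift of the ring A carbon, and sets out from 17. LiN(SiMe3)2 and CF3CO2CH2CF3 (THF, −78 °C) give 4-[(2S)-6-bromo-8-methoxy-4-oxo-3-(trifluoroacetyl)chroman-2-yl]-2,6-dimethoxyphenyl pivalate F2, used crude. Diazo transfer with MsN3 and Et3N in MeCN gives 4-[(2R)-6-bromo-3-diazo-8-methoxy-4-oxochroman-2-yl]-2,6-dimethoxyphenyl pivalate F3 (same spatial arrangement at C2; the descriptor changes by priority). Irradiation at 350 nm in MeOH, then equilibration of the cis/trans ester mixture with catalytic NaOMe in MeOH at 0 °C, comes back to the route at 20.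

Step 3 may give acylation para to the methoxy group or incomplete rearrangement. The fallback sets out from 3 and fixes the regiochemistry by ortho-specific formylation (MgCl2, Et3N, paraformaldehyde, MeCN, reflux), which gives 5-bromo-2-hydroxy-3-methoxybenzaldehyde F4. MeMgBr (2.2 equiv, THF, 0 °C) gives racemic 4-bromo-2-(1-hydroxyethyl)-6-methoxyphenol F5, and MnO2 in CH2Cl2 comes back to the route at 6.

Further compounds
F1 | step 7 | 4-[(2S,4S)-6-bromo-4-hydroxy-8-methoxychroman-2-yl]-2,6-dimethoxyphenyl pivalate (2,4-cis) | Brc1cc(OC)c2c(c1)[C@@H](O)C[C@@H](c1cc(OC)c(OC(=O)C(C)(C)C)c(OC)c1)O2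
F2 | step 8 | 4-[(2S)-6-bromo-8-methoxy-4-oxo-3-(trifluoroacetyl)chroman-2-yl]-2,6-dimethoxyphenyl pivalate (C3 epimers/enol) | Brc1cc(OC)c2c(c1)C(=O)C(C(=O)C(F)(F)F)[C@@H](c1cc(OC)c(OC(=O)C(C)(C)C)c(OC)c1)O2
F3 | step 8 | 4-[(2R)-6-bromo-3-diazo-8-methoxy-4-oxochroman-2-yl]-2,6-dimethoxyphenyl pivalate | Brc1cc(OC)c2c(c1)C(=O)C(=[N+]=[N-])[C@@H](c1cc(OC)c(OC(=O)C(C)(C)C)c(OC)c1)O2
F4 | step 3 | 5-bromo-2-hydroxy-3-methoxybenzaldehyde | COc1cc(Br)cc(C=O)c1O
F5 | step 3 | 4-bromo-2-(1-hydroxyethyl)-6-methoxyphenol (racemic) | COc1cc(Br)cc(C(C)O)c1O
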